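# Proposed synthesis of kaempferol 3,7-di-O-sulfate (16)

## Analysis of the target

Target 16 is a flavonol: ring A (benzo) is fused to ring C (4H-pyran-4-one), ring B (4-hydroxyphenyl) sits on C2, and oxygen is attached at C3, C5, C7 and C4'. It has no stereocentre, so stereocentres may be used as scaffolding on the way, provided they vanish when ring C becomes aromatic. Two of the four hydroxyls are sulfate half-esters, the enolic O3 and the phenolic O7, while O5 and O4' are free. The sulfates are the sensitive groups: they are strongly acidic, water-soluble and hydrolysed by acid, so they should be installed late, carried as salts and followed only by neutral chemistry. The skeleton is simple; the difficulty is telling four hydroxyls apart. O5 is held in a hydrogen bond to the C4 carbonyl and is the least reactive; O4' is about as reactive as O7 and needs a mask that leaves under neutral conditions after sulfation; O5 and O7 need masks during ring construction that come off before sulfation without disturbing O4'. The plan rests on ring C: O1–C2 and C3–O3 are two C–O bonds on neighbouring carbons, the pattern of an epoxide opened by a phenol oxygen. If C2, C3 and the C4 carbon come from an aryl glycidate and O1 from a ring A phenol, the only ring bond left to make is C4–C4a, an aryl ketone bond ortho to O1 on a very electron-rich ring.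

## Retrosynthetic reasoning

**O4'–benzyl bond (16 from 15).** The last bond cut is the benzyl–oxygen bond at C4' of 15. A benzyl ether is the phenol mask that leaves under neutral reducing conditions, which the sulfate half-esters of 16 tolerate. The forward step must cleave this benzylic C–O bond without reducing C2=C3 of ring C or breaking an O–S bond.

**O3–S and O7–S bonds (15 from 14).** Both sulfur–oxygen bonds are cut together, which leads to triol 14 with only O4' masked. In 14 the selection is made by the molecule: O5 is tied to C4=O by its hydrogen bond, so the forward sulfation only has to stop after O7 and O3 have reacted.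

**The two O–allyl bonds on ring A (14 from 13).** Ring A must carry two ethers while ring C is built, so that its phenol is a single nucleophile and the ring is activated for acylation. Allyl is chosen because its removal by zerovalent palladium with an amine scavenger leaves the benzyl ether of ring B and the free enol at C3 untouched.

**C2=C3 unsaturation (13 from 11, through 12).** Adding two hydrogens across C2–C3 leads back to dihydroflavonol 11, where C2 and C3 are sp3 carbons each bearing one oxygen, as an epoxide-based construction requires. Forward, the oxidant has to spare allyl and benzyl ethers; an aerobic base-mediated oxidation through dione 12 does so. It also erases both stereocentres, so their configuration in 11 does not matter for 16.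

**C4–C4a (11 from 8; key disconnection).** Ring C of 11 is opened at C4–C4a to give hydroxy acid 8. This is the only ring bond that is neither a C–O bond nor part of the three-carbon unit. The ring A carbon involved is flanked by the ether oxygen and one allyloxy group and is para to the other. Ring A of 8 is symmetric, so the two ortho carbons are equivalent. The forward reaction has to activate the carboxyl group (mixed anhydride 9) enough to acylate the ring but not enough to ionise the benzylic C2–O1 bond; the hydroxyl passes through as the transient ester in 10.

**O1–C2 (8 from 7, then 7 from 6 and 3).** After ester hydrolysis (8 from 7), the bond between the benzylic carbon and the ring A oxygen is cut, giving glycidate 6 and phenol 3. The cut is made here and not at C3–O because the benzylic carbon of 6 is the electrophilic end of the epoxide. The forward step needs O-alkylation of the phenoxide of 3 and attack at the benzylic carbon. Inversion there on the trans epoxide gives the anti product that closes to the trans ring, although either diastereomer would serve.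

**Epoxide (6 from 4 and 5).** Glycidate 6 is cut across its C2–C3 bond and one C–O bond into aldehyde 4 and chloro ester 5, a glycidic ester condensation. One step supplies C2, C3, C4 and the oxygen on C3, with ring B and its benzyl mask already in place.

**O–allyl bonds of 3 (3 from 1 and 2).** Phenol 3 is cut at both O–allyl bonds to triol 1 and bromide 2. Because 1 is threefold symmetric, any two hydroxyls may react; the forward step only has to stop at the diether and favour O- over C-alkylation.

## Alternatives that were turned down

**Alternative 1:** Crossed Claisen with a benzodioxinone.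
- Disconnection: C3–C4 and O1–C2. Ring A comes as the acetonide-locked salicylate A2 (2,2-dimethyl-5,7-bis(methoxymethoxy)-4H-1,3-benzodioxin-4-one). Ring B with C2, C3 and O3 comes as ketone A3 (1-[4-(benzyloxy)phenyl]-2-(methoxymethoxy)ethan-1-one).
- Forward key step: the lithium enolate of A3 adds to the carbonyl of A2, the ketal collapses and frees the phenoxide that becomes O1. An acidic alcoholic work-up then closes O1–C2 by cyclodehydration and removes every acetal, giving A1 (2-[4-(benzyloxy)phenyl]-3,5,7-trihydroxy-4H-chromen-4-one), which is the same compound as 14.
- For it: it is convergent, works at the final oxidation level, makes no stereocentres and needs no dehydrogenation or separate ring A unmasking.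
- Against it: the carbonyl of A2 is flanked by two ortho oxygens and conjugated to three donor oxygens, so it is a hindered and deactivated electrophile. The α-oxygenated enolate of A3 can acylate on oxygen, and the acidic diketone product consumes a second equivalent of enolate. Both partners need several steps, including acetal protection of a chelated phenol.
- Comparison: on convergence and step count this alternative is stronger, since it reaches 14 in fewer operations. The chosen route offers bulk starting materials, no cryogenic enolate chemistry, and a ring closure in which the reactive partner is an exceptionally nucleophilic arene and not a deactivated ester.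

**Alternative 2:** Carbonylative three-component annulation.
- Disconnection: C4a–C4, C4–C3 and O1–C2, with C4 supplied by A6. The partners are iodophenol A5 (2-iodo-3,5-bis(methoxymethoxy)phenol), carbon monoxide A6 and alkyne A7 (1-(benzyloxy)-4-ethynylbenzene).
- Forward key step: the C–I bond of A5 adds to zerovalent palladium, A6 inserts, the acyl palladium couples with the acetylide of A7, and the phenol adds 6-endo to the ynone in an amine solvent. The product is A4 (2-[4-(benzyloxy)phenyl]-5,7-bis(methoxymethoxy)-4H-chromen-4-one).
- For it: two C–C bonds and one C–O bond form in one flask under mild conditions, and ring C is aromatic at once.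
- Against it: A4 has hydrogen at C3, so the oxygen that must carry a sulfate is missing. Installing it (metalation and oxidation, or epoxidation of an electron-poor enone) costs at least two steps on a substrate with acid-labile acetals. The 5-exo closure to the benzofuranone isomer competes, A5 needs a site-selective iodination, and a toxic gas is required.
- Comparison: bond economy in the key step is better than in the chosen route, but the chosen route carries O3 from the glycidate and so avoids a late C–H oxidation.

**Alternative 3:** Mentzer thermal union.
- Disconnection: C4–C4a and O1–C2 in one operation, from unprotected 1 and keto ester A9 (ethyl 2-(benzoyloxy)-3-[4-(benzyloxy)phenyl]-3-oxopropanoate).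
- Forward key step: neat heating makes the ring carbon of 1 attack the ester carbonyl and a phenol oxygen condense with the ketone. This gives A8 (3-(benzoyloxy)-2-[4-(benzyloxy)phenyl]-5,7-dihydroxy-4H-chromen-4-one), with O3 and ring B in place.
- For it: it is the shortest route, needs no protecting groups on ring A, poses no regiochemical question because 1 is symmetric, and would reach 14 after removal of the benzoate.
- Against it: the fusion temperature stresses the benzyl ether and the α-acyloxy keto ester (acyl migration, fragmentation). Closure through the ketone carbon to the isomeric lactone competes, and the outcome of a melt reaction is hard to predict or steer.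
- Comparison: on step economy this alternative is clearly stronger. The chosen route offers bond formations at or near room temperature with a defined site of reaction and purifiable intermediates at each stage.

Key step: step 5

Assumption: intermediates with stereocentres are racemic and one enantiomer is drawn; the sulfate half-esters of 15 and 16 are drawn as free acids, as in the target, but would be handled as ammonium or potassium salts and set free, if wanted, only by a final cold cation-exchange pass.

## Route

Step 1
Reactants: 1 phloroglucinol; 2 allyl bromide
Product: 3 3,5-bis(allyloxy)phenol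
Conditions: 2 (2.0 equiv), K2CO3 (2.2 equiv), DMF, 0 °C → rt, argon
Reagents that add atoms: none
Why: Williamson etherification; a potassium phenoxide in a dipolar aprotic solvent alkylates at oxygen, and with two equivalents of 2 the diether should be the main component of a statistical mixture from which mono- and triether are separated and recycled.

Step 2
Reactants: 4 4-(benzyloxy)benzaldehyde; 5 methyl chloroacetate
Product: 6 methyl trans-3-[4-(benzyloxy)phenyl]oxirane-2-carboxylate (racemic; 2R,3S enantiomer drawn)
Conditions: NaOMe (1.5 equiv), MeOH, −10 °C → rt
Reagents that add atoms: none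
Why: Darzens glycidic ester condensation; the aldol step is reversible and the anti chlorohydrin alkoxide closes faster by intramolecular SN2, so the trans epoxide should predominate, which fixes the two new stereocentres relative to each other.

Step 3
Reactants: 6 methyl trans-3-[4-(benzyloxy)phenyl]oxirane-2-carboxylate; 3 3,5-bis(allyloxy)phenol
Product: 7 methyl (2R*,3R*)-3-[3,5-bis(allyloxy)phenoxy]-3-[4-(benzyloxy)phenyl]-2-hydroxypropanoate
Conditions: 3 (1.1 equiv), Cs2CO3 (0.3 equiv), DMF, 60 °C
Reagents that add atoms: none
Why: Base-catalysed SN2 opening of an aryl glycidate by a phenoxide at the benzylic carbon, which the para-benzyloxyphenyl ring activates while the ester disfavours attack at the adjacent carbon; inversion on the trans epoxide sets the anti (2R*,3R*) relationship, and a minor diastereomer would do no harm because both centres are erased in step 6. The cesium phenoxide in DMF should react at oxygen and not at a ring carbon.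

Step 4
Reactants: 7 methyl (2R*,3R*)-3-[3,5-bis(allyloxy)phenoxy]-3-[4-(benzyloxy)phenyl]-2-hydroxypropanoate
Product: 8 (2R*,3R*)-3-[3,5-bis(allyloxy)phenoxy]-3-[4-(benzyloxy)phenyl]-2-hydroxypropanoic acid
Conditions: LiOH·H2O (1.5 equiv), THF/H2O, 0 °C → rt; then cold 1 M HCl to pH 3
Reagents that add atoms: lithium hydroxide, [Li+].[OH-]
Why: Ester saponification by acyl–oxygen cleavage; the benzylic aryl ether and the allyl and benzyl ethers are stable to hydroxide, and the brief cold acidification is too mild to ionise the benzylic C–O bond.

Step 5
Reactants: 8 (2R*,3R*)-3-[3,5-bis(allyloxy)phenoxy]-3-[4-(benzyloxy)phenyl]-2-hydroxypropanoic acid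
Product: 11 trans-5,7-bis(allyloxy)-2-[4-(benzyloxy)phenyl]-3-hydroxychroman-4-one (racemic), via bis(trifluoroacetyl) mixed anhydride 9 (not isolated), via chromanone 3-trifluoroacetate 10 (not isolated)
Conditions: (CF3CO)2O (3 equiv), CH2Cl2 (0.02 M), 0 °C → rt; concentrate; MeOH, NaHCO3 (cat.), rt
Reagents that add atoms: none
Why: Trifluoroacetic anhydride acylates both the carboxyl and the hydroxyl of 8 to give 9, in which the substrate carbonyl of the mixed anhydride is the electrophile and trifluoroacetate the leaving group. The ring A carbon flanked by the ether oxygen and one allyloxy group and para to the other attacks this carbonyl and the arenium ion loses a proton, forming C4–C4a; the closest known reaction type is the intramolecular Friedel–Crafts acylation of 3-aryloxypropanoic acids to chroman-4-ones. Ring C closes in the 6-exo-trig mode with respect to the acyl carbon, the only ring size the tether allows. No stereocentre is formed: C2 and C3 keep the anti relationship from step 3 and appear trans-diequatorial, and any epimerisation at C3 through the enol is irrelevant because step 6 erases both centres. The step needs site selectivity on ring A and chemoselectivity against ionisation of the benzylic C2–O1 bond. Only the two equivalent ortho carbons can reach the acyl carbon, and dilution suppresses intermolecular acylation. The adjacent trifluoroacetoxy and acyl groups destabilise a cation at C2 and no Lewis or mineral acid is present, so the benzylic ether should survive. Methanolysis then removes the labile trifluoroacetate from 10.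

Step 6
Reactants: 11 trans-5,7-bis(allyloxy)-2-[4-(benzyloxy)phenyl]-3-hydroxychroman-4-one
Product: 13 5,7-bis(allyloxy)-2-[4-(benzyloxy)phenyl]-3-hydroxy-4H-chromen-4-one, via chromane-3,4-dione 12 (not isolated)
Conditions: KOAc (2 equiv), O2 (1 atm), DMF, 60 °C
Reagents that add atoms: none
Why: Base-mediated aerobic dehydrogenation of a dihydroflavonol; acetate enolises the α-hydroxy ketone toward C3, the enediol is oxidised by O2 to dione 12 as benzoin is oxidised to benzil, and 12 tautomerises through its acidic C2–H to the aromatic 3-hydroxypyranone, so both stereocentres disappear. Allyl and benzyl ethers are inert to O2 and to a weak base.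

Step 7
Reactants: 13 5,7-bis(allyloxy)-2-[4-(benzyloxy)phenyl]-3-hydroxy-4H-chromen-4-one
Product: 14 2-[4-(benzyloxy)phenyl]-3,5,7-trihydroxy-4H-chromen-4-one
Conditions: Pd(PPh3)4 (5 mol %), morpholine (10 equiv), THF, rt
Reagents that add atoms: none
Why: Tsuji–Trost deallylation; zerovalent palladium ionises each aryl allyl ether to a π-allyl complex and a phenoxide, and morpholine traps the allyl group irreversibly. The benzyl ether cannot ionise in this way and the enol at C3 is not affected.

Step 8
Reactants: 14 2-[4-(benzyloxy)phenyl]-3,5,7-trihydroxy-4H-chromen-4-one
Product: 15 2-[4-(benzyloxy)phenyl]-5-hydroxy-4-oxo-4H-chromene-3,7-diyl bis(hydrogen sulfate)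
Conditions: Me3N·SO3 (4 equiv), Et3N (6 equiv), DMF, rt
Reagents that add atoms: sulfur trioxide–trimethylamine complex, C[N+](C)(C)S(=O)(=O)[O-]
Why: O-sulfation by transfer of SO3 from an amine complex to a phenoxide or enolate; the acidic 7-OH reacts first and the 3-OH next, while the 5-OH, chelated to C4=O and further deactivated by the neighbouring anionic sulfates, should stay free at room temperature. O4' is blocked by benzyl.

Step 9
Reactants: 15 2-[4-(benzyloxy)phenyl]-5-hydroxy-4-oxo-4H-chromene-3,7-diyl bis(hydrogen sulfate)
Product: 16 kaempferol 3,7-di-O-sulfate, 5-hydroxy-2-(4-hydroxyphenyl)-4-oxo-4H-chromene-3,7-diyl bis(hydrogen sulfate)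
Conditions: H2 (1 atm), 10% Pd/C, MeOH/H2O, rt
Reagents that add atoms: none
Why: Hydrogenolysis of a benzyl aryl ether; anionic sulfate monoesters and the C2=C3 bond of the chromone are not reduced at atmospheric pressure, and the neutral medium keeps the sulfates from hydrolysing.

## Compound list

1 | phloroglucinol | Oc1cc(O)cc(O)c1 | starting material
2 | allyl bromide | C=CCBr | starting material
3 | 3,5-bis(allyloxy)phenol | Oc1cc(OCC=C)cc(OCC=C)c1 | intermediate
4 | 4-(benzyloxy)benzaldehyde | O=Cc1ccc(OCc2ccccc2)cc1 | starting material
5 | methyl chloroacetate | COC(=O)CCl | starting material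
6 | methyl trans-3-[4-(benzyloxy)phenyl]oxirane-2-carboxylate (racemic; 2R,3S drawn) | COC(=O)[C@@H]1O[C@H]1c1ccc(OCc2ccccc2)cc1 | intermediate
7 | methyl (2R*,3R*)-3-[3,5-bis(allyloxy)phenoxy]-3-[4-(benzyloxy)phenyl]-2-hydroxypropanoate (racemic) | C(c1ccccc1)Oc1ccc(cc1)[C@@H](Oc1cc(OCC=C)cc(OCC=C)c1)[C@H](C(=O)OC)O | intermediate
8 | (2R*,3R*)-3-[3,5-bis(allyloxy)phenoxy]-3-[4-(benzyloxy)phenyl]-2-hydroxypropanoic acid (racemic) | C(c1ccccc1)Oc1ccc(cc1)[C@@H](Oc1cc(OCC=C)cc(OCC=C)c1)[C@H](C(=O)O)O | intermediate
9 | (2R*,3R*)-3-[3,5-bis(allyloxy)phenoxy]-3-[4-(benzyloxy)phenyl]-2-(trifluoroacetoxy)propanoic trifluoroacetic anhydride (racemic) | C(c1ccccc1)Oc1ccc(cc1)[C@@H](Oc1cc(OCC=C)cc(OCC=C)c1)[C@H](C(=O)OC(=O)C(F)(F)F)OC(=O)C(F)(F)F | intermediate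
10 | trans-5,7-bis(allyloxy)-2-[4-(benzyloxy)phenyl]-4-oxochroman-3-yl trifluoroacetate (racemic) | C(c1ccccc1)Oc1ccc(cc1)[C@@H]2[C@H](C(=O)c3c(OCC=C)cc(OCC=C)cc3O2)OC(=O)C(F)(F)F | intermediate
11 | trans-5,7-bis(allyloxy)-2-[4-(benzyloxy)phenyl]-3-hydroxychroman-4-one (racemic; 2R,3R drawn) | C(c1ccccc1)Oc1ccc(cc1)[C@@H]2[C@H](C(=O)c3c(OCC=C)cc(OCC=C)cc3O2)O | intermediate
12 | 5,7-bis(allyloxy)-2-[4-(benzyloxy)phenyl]chromane-3,4-dione (racemic) | O=C1C(=O)c2c(OCC=C)cc(OCC=C)cc2O[C@@H]1c1ccc(OCc2ccccc2)cc1 | intermediate
13 | 5,7-bis(allyloxy)-2-[4-(benzyloxy)phenyl]-3-hydroxy-4H-chromen-4-one | O=c1c(O)c(-c2ccc(OCc3ccccc3)cc2)oc2cc(OCC=C)cc(OCC=C)c12 | intermediate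
14 | 2-[4-(benzyloxy)phenyl]-3,5,7-trihydroxy-4H-chromen-4-one | O=c1c(O)c(-c2ccc(OCc3ccccc3)cc2)oc2cc(O)cc(O)c12 | intermediate
15 | 2-[4-(benzyloxy)phenyl]-5-hydroxy-4-oxo-4H-chromene-3,7-diyl bis(hydrogen sulfate) | O=c1c(OS(=O)(=O)O)c(-c2ccc(OCc3ccccc3)cc2)oc2cc(OS(=O)(=O)O)cc(O)c12 | intermediate
16 | kaempferol 3,7-di-O-sulfate | O=c1c(OS(=O)(=O)O)c(-c2ccc(O)cc2)oc2cc(OS(=O)(=O)O)cc(O)c12 | target

## Step count and least certain steps

Total step count: 9. Longest linear sequence: 8 steps (steps 2 to 9 from 4; the branch from 1 through steps 1 and 3 to 9 is equally long).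

**Step 5 (key step).** The trifluoroacetic acid set free may ionise the benzylic C2–O1 bond, with loss of the ring A phenol before ring closure. The electron-poor α-trifluoroacetoxy acyl group may also react slowly, which gives time for intermolecular acylation or trifluoroacetylation of ring A. The fallback keeps the same bond formation but uses a discrete acid chloride and a Lewis acid at low temperature, with no Brønsted acid present. It sets out from 8:
- Ac2O in pyridine followed by aqueous work-up gives (2R*,3R*)-2-acetoxy-3-[3,5-bis(allyloxy)phenoxy]-3-[4-(benzyloxy)phenyl]propanoic acid F1.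
- Oxalyl chloride with catalytic DMF in CH2Cl2 gives (2R*,3R*)-2-acetoxy-3-[3,5-bis(allyloxy)phenoxy]-3-[4-(benzyloxy)phenyl]propanoyl chloride F2.
- SnCl4 in CH2Cl2 at −78 °C closes the ring to trans-5,7-bis(allyloxy)-2-[4-(benzyloxy)phenyl]-4-oxochroman-3-yl acetate F3.
- K2CO3 in MeOH at 0 °C removes the acetate and returns the route to 11.

**Step 3.** The phenoxide of 3 is ambident, so alkylation at a ring carbon can compete with O-alkylation. Attack at the carbon next to the ester and acyl transfer from the methyl ester to the phenoxide are further leaks. The fallback makes the same C–O bond by a Mitsunobu substitution and sets out from 4: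
- Horner–Wadsworth–Emmons olefination with trimethyl phosphonoacetate (NaH, THF) gives methyl (E)-3-[4-(benzyloxy)phenyl]prop-2-enoate F4.
- Dihydroxylation (catalytic OsO4, N-methylmorpholine N-oxide, acetone/H2O) gives racemic methyl (2R*,3S*)-3-[4-(benzyloxy)phenyl]-2,3-dihydroxypropanoate F5.
- Mitsunobu reaction of F5 with 3 (PPh3, diisopropyl azodicarboxylate, THF) should substitute the more reactive benzylic hydroxyl with inversion. This gives the same racemic diastereomer and rejoins the route at 7.

**Step 6.** Under base the C3 enolate can expel the ring A phenoxide (ring opening by β-elimination), followed by contraction to a benzofuranone. The flavonol anion, once formed, can also be cleaved further by O2. The fallback changes the order of events so that the dehydrogenation is done on a substrate with a chelated 5-OH and without alkenes. It sets out from 11: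
- Pd(PPh3)4 and morpholine in THF give trans-2-[4-(benzyloxy)phenyl]-3,5,7-trihydroxychroman-4-one F6.
- I2 and KOAc in hot acetic acid dehydrogenate F6 and rejoin the route at 14.

**Step 8.** Sulfation may stop at the 7-monosulfate because O3 is hindered and hydrogen-bonded, and forcing it may begin to sulfate O5. The resulting mixture of ionic products would be hard to separate. The fallback uses neutral, chromatographable sulfate diesters and sets out from 14:
- 2,2,2-Trichloroethyl chlorosulfate, Et3N and 4-(dimethylamino)pyridine in THF give 2-[4-(benzyloxy)phenyl]-5-hydroxy-4-oxo-4H-chromene-3,7-diyl bis(2,2,2-trichloroethyl) bis(sulfate) F7, which is purified on silica.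
- Zn dust with ammonium formate in MeOH removes both trichloroethyl groups by reductive fragmentation and rejoins the route at 15.

**Step 1.** The alkylation gives a statistical spread of mono-, di- and triethers, and allylation at ring carbons erodes it further. The fallback over-alkylates and then removes one group, and sets out from 1:
- Excess 2 with K2CO3 in acetone at reflux gives the neutral 1,3,5-tris(allyloxy)benzene F8, from which phenolic by-products are washed out with base.
- Pd(PPh3)4 with K2CO3 in MeOH removes one allyl group. Ionising a second allyl ether from the resulting phenoxide would require a dianion as leaving group, so the reaction should slow markedly after the first cleavage. The route is rejoined at 3.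

## Further compounds

F1 | step 5 | (2R*,3R*)-2-acetoxy-3-[3,5-bis(allyloxy)phenoxy]-3-[4-(benzyloxy)phenyl]propanoic acid | C(c1ccccc1)Oc1ccc(cc1)[C@@H](Oc1cc(OCC=C)cc(OCC=C)c1)[C@H](C(=O)O)OC(C)=O
F2 | step 5 | (2R*,3R*)-2-acetoxy-3-[3,5-bis(allyloxy)phenoxy]-3-[4-(benzyloxy)phenyl]propanoyl chloride | C(c1ccccc1)Oc1ccc(cc1)[C@@H](Oc1cc(OCC=C)cc(OCC=C)c1)[C@H](C(=O)Cl)OC(C)=O
F3 | step 5 | trans-5,7-bis(allyloxy)-2-[4-(benzyloxy)phenyl]-4-oxochroman-3-yl acetate | C(c1ccccc1)Oc1ccc(cc1)[C@@H]2[C@H](C(=O)c3c(OCC=C)cc(OCC=C)cc3O2)OC(C)=O
F4 | step 3 | methyl (E)-3-[4-(benzyloxy)phenyl]prop-2-enoate | COC(=O)/C=C/c1ccc(OCc2ccccc2)cc1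
F5 | step 3 | methyl (2R*,3S*)-3-[4-(benzyloxy)phenyl]-2,3-dihydroxypropanoate | C(c1ccccc1)Oc1ccc(cc1)[C@H](O)[C@H](C(=O)OC)O
F6 | step 6 | trans-2-[4-(benzyloxy)phenyl]-3,5,7-trihydroxychroman-4-one | C(c1ccccc1)Oc1ccc(cc1)[C@@H]2[C@H](C(=O)c3c(O)cc(O)cc3O2)O
F7 | step 8 | 2-[4-(benzyloxy)phenyl]-5-hydroxy-4-oxo-4H-chromene-3,7-diyl bis(2,2,2-trichloroethyl) bis(sulfate) | O=c1c(OS(=O)(=O)OCC(Cl)(Cl)Cl)c(-c2ccc(OCc3ccccc3)cc2)oc2cc(OS(=O)(=O)OCC(Cl)(Cl)Cl)cc(O)c12
F8 | step 1 | 1,3,5-tris(allyloxy)benzene | C=CCOc1cc(OCC=C)cc(OCC=C)c1
A1 | alternative 1 | 2-[4-(benzyloxy)phenyl]-3,5,7-trihydroxy-4H-chromen-4-one | O=c1c(O)c(-c2ccc(OCc3ccccc3)cc2)oc2cc(O)cc(O)c12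
A2 | alternative 1 | 2,2-dimethyl-5,7-bis(methoxymethoxy)-4H-1,3-benzodioxin-4-one | CC1(C)OC(=O)c2c(OCOC)cc(OCOC)cc2O1
A3 | alternative 1 | 1-[4-(benzyloxy)phenyl]-2-(methoxymethoxy)ethan-1-one | COCOCC(=O)c1ccc(OCc2ccccc2)cc1
A4 | alternative 2 | 2-[4-(benzyloxy)phenyl]-5,7-bis(methoxymethoxy)-4H-chromen-4-one | O=c1cc(-c2ccc(OCc3ccccc3)cc2)oc2cc(OCOC)cc(OCOC)c12
A5 | alternative 2 | 2-iodo-3,5-bis(methoxymethoxy)phenol | Oc1cc(OCOC)cc(OCOC)c1I
A6 | alternative 2 | carbon monoxide | [C-]#[O+]
A7 | alternative 2 | 1-(benzyloxy)-4-ethynylbenzene | C#Cc1ccc(OCc2ccccc2)cc1
A8 | alternative 3 | 3-(benzoyloxy)-2-[4-(benzyloxy)phenyl]-5,7-dihydroxy-4H-chromen-4-one | O=C(Oc1c(-c2ccc(OCc3ccccc3)cc2)oc2cc(O)cc(O)c2c1=O)c1ccccc1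
A9 | alternative 3 | ethyl 2-(benzoyloxy)-3-[4-(benzyloxy)phenyl]-3-oxopropanoate | CCOC(=O)C(OC(=O)c1ccccc1)C(=O)c1ccc(OCc2ccccc2)cc1
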